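## Structural features

The target is an ether-linked biflavonoid. One half is a (2S)-5-hydroxy-7-methoxyflavanone (phloroglucinol-type ring A, dihydropyranone ring C, aryl ring B). Ring B carries a free 4'-hydroxyl and, at the neighbouring 3'-position, an aryloxy bridge to the para position of the 2-aryl ring (ring F) of a 5,7-dihydroxyflavone (pyranone ring D fused to benzene ring E).

The only stereocentre is C2 of ring C, a benzylic carbon bonded to O1 and to ring B. It has no stereogenic neighbour, so the task is absolute control, not relative control.

That centre is fragile in three ways. Base opens the β-aryloxy ketone to the 2'-hydroxychalcone (retro-oxa-Michael reaction). The free 4'-hydroxyl allows a quinone-methide pathway. Acid can ionise the C2–O1 bond, because ring B is a para-oxygenated benzyl group.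

The flavone half is robust, but its construction needs enolate chemistry under strong base, which a flavanone would not survive. Of the five oxygens on rings A, B and E, four must end as free phenols and one (7-O of ring A) as a methyl ether; the 5-OH of ring A is distinguished only by being peri to the C4 carbonyl.

The real difficulty is therefore the order of events: C2 must be set in high enantiomeric purity and then kept through the construction of rings D and E and through the final unmasking.

The key step exploits the O1–C8a bond. The oxygen of an (S)-configured benzylic carbinol is joined to the brominated carbon C8a of ring A without breaking the C–O bond at the stereocentre. C4 is left as a methylene group, which the oxygens of ring A ortho and para to C4a (O1, 5-O, 7-O) later activate for oxidation.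

## Logic of the disconnections

**17 ⇒ 16.** Cut: the three O–CH2Ph bonds (4'-O of ring B, 5-O and 7-O of ring E) and the O–CH3 bond at C5 of ring A. Reason: all phenols must be masked through enolate, palladium and oxidation chemistry, and the 5-methoxy group is the one methyl ether a chelating Lewis acid can tell from its 7-neighbour. Gain: one fully protected precursor and a single closing operation. Demand: the Lewis acid must spare the 7-methyl ether, the diaryl ether and the C2–O1 bond.

**16 ⇒ 15 ⇒ 14.** Cut: the C4=O bond, taken back through the C4 carbinol to a C4 methylene group. Reason: without its ketone, ring C has no acidic C3–H and cannot open by retro-oxa-Michael reaction, so the stereocentre of 14 is indifferent to strong base. Gain: the flavone half can be built after the stereocentre exists. Demand: the oxidation must choose C4 (benzylic to ring A) over C2 (benzylic to ring B and α to oxygen), and the second oxidation must be non-basic.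

**14 ⇒ 13 ⇒ 10 + 12.** Cut: O1–C2 of ring D (dehydration), then C2–C3 of ring D, the bond between the ester carbon of 10 and the methyl carbon of 12. Reason: the ester carbon is already at the oxidation level of flavone C2, and ring E with its acetyl group is a cheap, symmetric building block. Gain: the whole flavone half shrinks to 12 plus a one-carbon tag on 10. Demand: the hindered enolate of 12 must acylate with a methyl ester, and the acid that closes ring D must be too mild to ionise the C2–O1 bond of ring C. For that reason the tag is a methyl ester, used directly as the electrophile, and not a tert-butyl ester that would need acid for its removal.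

**10 ⇒ 9 (key).** Cut: O1–C8a of ring C. Reason: this is the only ring bond whose formation leaves every bond at the stereocentre intact, and the electrophilic carbon is an aryl bromide that survives all earlier steps. Gain: ring C opens to an acyclic 1,3-diarylpropan-1-ol whose single stereocentre is a simple secondary carbinol. Demand: C–O reductive elimination at palladium must beat β-hydride elimination from a secondary benzylic alkoxide.

**9 ⇒ 8.** Cut: the C–H bond at the carbinol carbon (future C2). Reason: an aryl alkyl ketone is the best-understood substrate class for reagent-controlled enantioselective reduction. Gain: the stereocentre is replaced by a prochiral carbonyl group. Demand: the catalyst must differentiate the aryl group from the CH2CH2Ar chain, and the ester must not be reduced.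

**8 ⇒ 7 ⇒ 6 + 3.** Cut: after formal dehydrogenation to the enone, the C3–C4 bond (flavan numbering), between the methyl carbon of 6 and the formyl carbon of 3. Reason: an aldol condensation joins two simple aromatic pieces and places bromine exactly at the future C8a. Gain: the three-carbon chain is assembled in one step from a methyl ketone and an aldehyde. Demand: the condensation must spare the methyl ester, and the C=C reduction must spare the aryl bromide and the benzyl ether, which excludes hydrogenation over palladium.

**6 ⇒ 4 + 5.** Cut: the bond between the bridging oxygen and ring F. Reason: the para ester activates the fluoride for addition–elimination and is at the same time the tag needed later. Gain: the diaryl ether comes from two catalogue compounds without a metal. Demand: the phenoxide must react faster than the ester is attacked.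

**3 ⇒ 1 and 12 ⇒ 11.** Cut: the C4–C4a bond (formyl group on ring A) and two O–benzyl bonds. Reason: both are single, regioselective functionalisations of symmetric commercial arenes. Gain: all four starting materials are simple. Demand: formylation must occur next to bromine and not between the methoxy groups, and benzylation must stop before the hydrogen-bonded hydroxyl reacts.

## Other disconnections considered

**Alternative 1:** The cut is the C3–C4 bond of ring C.

- **Forward key step.** In the tosylate A2, C4 is the carbon of a 2-aryl-1,3-dithiane and C3 a primary CH2OTs group on the already configured ether carbon. A2 is (R) but has the same spatial arrangement as the (2S) product; the descriptor differs only because CH2OTs outranks the aryl group. LDA deprotonates the dithiane and the sulfur-stabilised carbanion displaces the tosylate to give the spiro dithioketal A1.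
- **In its favour.** C4 is at the ketone oxidation level from the outset and masked in a base-inert form, so the C2-versus-C4 question of a late oxidation never arises; on this point it is better than the chosen plan. Like the chosen plan it closes ring C without touching a bond at C2 (equal). The 5-oxygen carries a methoxymethyl group, which is easier to remove at the end than a peri-methyl ether (better).
- **Against it here.** The stereocentre must be made earlier by forming the O1–C2 aryl ether at a para-oxygenated benzylic carbon, where clean inversion competes with ionisation; the chosen plan sets it by a catalyst-controlled ketone reduction. The carbanion sits between two ortho substituents. The C2–H bond, benzylic and α to oxygen, invites E2 loss of the tosylate. LDA must tolerate the aryl bromide. The dithioketal must later be removed with a thiophilic metal salt or an oxidant in the presence of electron-rich rings. The bromide tag must still be turned into the flavone half by metal-catalysed coupling.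
- **Comparison.** Structurally both plans reach the same ring C. Mechanistically a hindered anionic alkylation replaces a catalytic C–O coupling. In step count, dithiane installation and removal plus the tag conversion make it longer by an estimated three to four operations.

**Alternative 2:** The cut removes four bonds of ring E of the flavone half (C8–C8a, C7–C8, C5–C6, C4a–C5).

- **Forward key step.** Irradiation of the pyranonyl diazoketone A4 triggers a Wolff rearrangement to a pyranonyl ketene (C8–C8a). This adds to the siloxyalkyne A5 in a [2+2] cycloaddition (C5–C6, C7–C8). Heating opens the cyclobutenone (4π) and closes the dienylketene (6π, C4a–C5) to the phenol A3 after tautomerisation.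
- **In its favour.** The conditions are neutral and need no strong base, which is milder than the enolate acylation of the chosen plan (better on this point). The 5-hydroxyl and the 7-siloxy group emerge fully differentiated (better than any desymmetrisation of a phloroglucinol).
- **Against it here.** The target needs both oxygens of ring E as free phenols, so the differentiation buys nothing. Ring E is available ready-made in 11. A4 needs a multi-step preparation through an acid chloride and diazomethane. The photochemical step is awkward to scale. The stereochemical problem is untouched: the bromide of A3 must still be extended into rings C and A, and conjugate reduction and C4 oxidation would then run in the presence of the flavone enone.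
- **Comparison.** Structurally it solves the easy half of the molecule. Mechanistically it is elegant and pericyclic where the chosen plan is classical. In step economy it is clearly longer.

**Alternative 3:** The cut is the C2–C3 bond of ring C.

- **Forward key step.** The diazomethyl ketone A7 loses N2 on the Rh2(PTTL)4 enantiomer that delivers the (2S) configuration, and the carbenoid carbon (C3) inserts into a C–H bond of the benzylic O–CH2 group. This forms ring C and the stereocentre together and gives A6.
- **In its favour.** It is the most convergent plan: stereocentre, ring and ketone appear in one catalytic step on the fully assembled skeleton. There is no late oxidation. The silyl and benzyl groups come off with fluoride and hydrogenolysis, with no peri-demethylation. On step count and on the final deprotection it is better than the chosen plan.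
- **Against it here.** A carbenoid from a diazomethyl ketone has no donor substituent and is highly reactive, so enantiofacial discrimination by the carboxylate ligands is least reliable for this class. The ortho ether oxygen can capture the carbenoid as a five-membered oxonium ylide, and a 1,2-shift would follow. Closure to a six-membered ring by C–H insertion is less favoured than five-membered closure. Addition to the neighbouring arene is a further escape. The diazoketone must be made late from a large acid chloride.
- **Comparison.** Structurally it is the most direct route. Mechanistically the whole stereochemical outcome rests on one step of uncertain selectivity, placed where material is most valuable. The chosen plan sets C2 early by a well-understood reduction and accepts about four more steps.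

Key step: step 6

Remark: the descriptor is (S) in 9 and at C2 in 10 and 13–17. The ring closure of step 6 does not change it, because the sequence-rule order O > aryl > CH2 is the same before and after.

Assumption: 15 is carried on as the mixture of its two C4 epimers, which converge on 16.

## Route

Step 1
Reactants: 1 1-bromo-3,5-dimethoxybenzene
Product: 3 2-bromo-4,6-dimethoxybenzaldehyde, via aryl iminium salt 2 (not isolated)
Conditions: POCl3, DMF, 0 → 90 °C; then ice/H2O
Reagents that add atoms: N,N-dimethylformamide CN(C)C=O (formyl carbon); water O (carbonyl oxygen)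
Why: Vilsmeier–Haack formylation; the chloroiminium ion should attack the ring position para to one methoxy group and ortho to the other (next to bromine), not the doubly ortho-flanked site between the methoxy groups, and the iminium salt 2 is hydrolysed to the aldehyde on aqueous work-up.

Step 2
Reactants: 4 1-[4-(benzyloxy)-3-hydroxyphenyl]ethanone; 5 methyl 4-fluorobenzoate
Product: 6 methyl 4-[5-acetyl-2-(benzyloxy)phenoxy]benzoate
Conditions: K2CO3, DMSO, 110 °C
Reagents that add atoms: none
Why: Nucleophilic aromatic substitution by addition–elimination; the phenoxide of 4 adds para to the ester of 5 and the Meisenheimer intermediate expels fluoride. The ester both activates the ring and is the carbon that later becomes C2 of the flavone.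

Step 3
Reactants: 6 methyl 4-[5-acetyl-2-(benzyloxy)phenoxy]benzoate; 3 2-bromo-4,6-dimethoxybenzaldehyde
Product: 7 methyl 4-{2-(benzyloxy)-5-[(2E)-3-(2-bromo-4,6-dimethoxyphenyl)prop-2-enoyl]phenoxy}benzoate
Conditions: NaOMe (0.5 equiv), MeOH/THF, rt
Reagents that add atoms: none
Why: Claisen–Schmidt condensation; 3 has no α-hydrogen, so only the cross product is expected, and E1cB loss of water gives the (E)-enone. Methoxide in methanol matches the methyl ester, so any transesterification is degenerate.

Step 4
Reactants: 7 methyl 4-{2-(benzyloxy)-5-[(2E)-3-(2-bromo-4,6-dimethoxyphenyl)prop-2-enoyl]phenoxy}benzoate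
Product: 8 methyl 4-{2-(benzyloxy)-5-[3-(2-bromo-4,6-dimethoxyphenyl)propanoyl]phenoxy}benzoate
Conditions: [(Ph3P)CuH]6 (0.3 equiv), H2O (3 equiv), THF/toluene, rt
Reagents that add atoms: none
Why: Conjugate reduction by the copper hydride hexamer; hydride goes to the β-carbon and water protonates the copper enolate. The reagent should leave the aryl bromide, the benzyl ether, the ester and the saturated ketone untouched, which hydrogenation over palladium would not.

Step 5
Reactants: 8 methyl 4-{2-(benzyloxy)-5-[3-(2-bromo-4,6-dimethoxyphenyl)propanoyl]phenoxy}benzoate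
Product: 9 methyl 4-{2-(benzyloxy)-5-[(1S)-3-(2-bromo-4,6-dimethoxyphenyl)-1-hydroxypropyl]phenoxy}benzoate
Conditions: (R)-2-methyl-CBS-oxazaborolidine (15 mol%), BH3·SMe2, THF, −20 °C; then MeOH
Reagents that add atoms: none
Why: Corey–Bakshi–Shibata reduction; the (R)-oxazaborolidine holds the ketone with the aryl group as the large substituent and delivers hydride to the face that gives the (S)-carbinol, the usual sense for aryl alkyl ketones with this catalyst. The benzoate ester is not reduced by borane at this temperature.

Step 6
Reactants: 9 methyl 4-{2-(benzyloxy)-5-[(1S)-3-(2-bromo-4,6-dimethoxyphenyl)-1-hydroxypropyl]phenoxy}benzoate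
Product: 10 methyl 4-{2-(benzyloxy)-5-[(2S)-5,7-dimethoxy-3,4-dihydro-2H-chromen-2-yl]phenoxy}benzoate
Conditions: Pd(OAc)2 (5 mol%), 2-(di-tert-butylphosphino)-1,1'-binaphthyl (6 mol%), Cs2CO3, toluene, 70 °C
Reagents that add atoms: none
Why: Palladium-catalysed intramolecular C–O cross-coupling of a secondary alcohol with an aryl bromide, the etherification counterpart of the Buchwald–Hartwig amination. Zerovalent palladium, formed from Pd(OAc)2 and the phosphine, inserts into the C8a–Br bond of ring A; carbonate deprotonates the bound carbinol to give a seven-membered aryl(alkoxo) complex of divalent palladium, and C–O reductive elimination releases ring C and returns zerovalent palladium. Ring C therefore closes as a six-membered ring by reductive elimination from that palladacycle, the only ring size open to a substrate with one hydroxyl and one halide. No stereocentre is created: the C–O bond at the carbinol carbon is never broken, so the configuration set in step 5 passes into C2 with retention. The selectivity that matters is reductive elimination against β-hydride elimination from the alkoxide, which would oxidise the carbinol back to the ketone and reduce the C–Br bond; the bulky, electron-rich di-tert-butylbiaryl phosphine crowds the metal and speeds reductive elimination. The bromide has one ortho substituent and both methoxy groups meta to it, so oxidative addition is not slowed by para donation. The weak, poorly soluble base Cs2CO3 is chosen so that the methyl ester and the benzyl ether are left alone.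

Step 7
Reactants: 11 1-(2,4,6-trihydroxyphenyl)ethanone (2,4,6-trihydroxyacetophenone)
Product: 12 1-[2,4-bis(benzyloxy)-6-hydroxyphenyl]ethanone
Conditions: BnBr (2.1 equiv), K2CO3, DMF, rt → 60 °C
Reagents that add atoms: benzyl bromide BrCc1ccccc1
Why: Williamson etherification; the para hydroxyl and one ortho hydroxyl are alkylated, and the remaining ortho hydroxyl, hydrogen-bonded to the acetyl group, should be too weakly nucleophilic to react with the limited amount of benzyl bromide.

Step 8
Reactants: 10 methyl 4-{2-(benzyloxy)-5-[(2S)-5,7-dimethoxy-3,4-dihydro-2H-chromen-2-yl]phenoxy}benzoate; 12 1-[2,4-bis(benzyloxy)-6-hydroxyphenyl]ethanone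
Product: 13 1-[2,4-bis(benzyloxy)-6-hydroxyphenyl]-3-(4-{2-(benzyloxy)-5-[(2S)-5,7-dimethoxy-3,4-dihydro-2H-chromen-2-yl]phenoxy}phenyl)propane-1,3-dione
Conditions: NaH (5 equiv), 12 (1.5 equiv), DMF, 0 °C → rt; then aq. NH4Cl
Reagents that add atoms: none
Why: Crossed Claisen condensation; the dianion of 12 (phenoxide and methyl ketone enolate) attacks the methyl ester of 10, methoxide leaves, and the diketone is withdrawn from the equilibrium as its stabilised enolate. The flavan 10 has no acidic C–H and no base-labile group, which is why ring C is carried without its ketone at this stage.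

Step 9
Reactants: 13 1-[2,4-bis(benzyloxy)-6-hydroxyphenyl]-3-(4-{2-(benzyloxy)-5-[(2S)-5,7-dimethoxy-3,4-dihydro-2H-chromen-2-yl]phenoxy}phenyl)propane-1,3-dione
Product: 14 5,7-bis(benzyloxy)-2-(4-{2-(benzyloxy)-5-[(2S)-5,7-dimethoxy-3,4-dihydro-2H-chromen-2-yl]phenoxy}phenyl)-4H-chromen-4-one
Conditions: TsOH·H2O (10 mol%), toluene, 60 °C
Reagents that add atoms: none
Why: Acid-catalysed cyclodehydration; the phenol adds to the aroyl carbonyl (6-exo-trig) to give the 2-hydroxychromanone hemiketal, which loses water to the 4-pyranone of ring D. Catalytic acid at moderate temperature is chosen because this dehydration is far easier than ionisation of the para-oxygenated benzylic C2–O1 bond of ring C, so the stereocentre should not be disturbed.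

Step 10
Reactants: 14 5,7-bis(benzyloxy)-2-(4-{2-(benzyloxy)-5-[(2S)-5,7-dimethoxy-3,4-dihydro-2H-chromen-2-yl]phenoxy}phenyl)-4H-chromen-4-one
Product: 15 5,7-bis(benzyloxy)-2-(4-{2-(benzyloxy)-5-[(2S)-4-hydroxy-5,7-dimethoxy-3,4-dihydro-2H-chromen-2-yl]phenoxy}phenyl)-4H-chromen-4-one (both C4 epimers)
Conditions: DDQ (2 equiv), CH2Cl2/H2O (18:1), 0 °C → rt
Reagents that add atoms: water O
Why: Benzylic oxidation by hydride abstraction with DDQ, the reaction type used to functionalise C4 of 5,7-dioxygenated flavans; the C4 cation is stabilised by the oxygens of ring A ortho (O1, 5-OMe) and para (7-OMe) to C4a and is captured by water. Ring B, with only one alkoxy group para to C1' and an aryloxy group meta to it, is the poorer donor, which should protect the C2–H bond.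

Step 11
Reactants: 15 5,7-bis(benzyloxy)-2-(4-{2-(benzyloxy)-5-[(2S)-4-hydroxy-5,7-dimethoxy-3,4-dihydro-2H-chromen-2-yl]phenoxy}phenyl)-4H-chromen-4-one
Product: 16 (2S)-2-[4-(benzyloxy)-3-{4-[5,7-bis(benzyloxy)-4-oxo-4H-chromen-2-yl]phenoxy}phenyl]-5,7-dimethoxy-2,3-dihydro-4H-chromen-4-one
Conditions: Dess–Martin periodinane, NaHCO3, CH2Cl2, 0 °C → rt
Reagents that add atoms: none
Why: Dess–Martin oxidation of a secondary benzylic alcohol; both epimers give the same ketone. The buffered, non-basic medium keeps the new flavanone from opening to the chalcone, so C2 is not epimerised.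

Step 12
Reactants: 16 (2S)-2-[4-(benzyloxy)-3-{4-[5,7-bis(benzyloxy)-4-oxo-4H-chromen-2-yl]phenoxy}phenyl]-5,7-dimethoxy-2,3-dihydro-4H-chromen-4-one
Product: 17 (2S)-2-{3-[4-(5,7-dihydroxy-4-oxo-4H-chromen-2-yl)phenoxy]-4-hydroxyphenyl}-5-hydroxy-7-methoxy-2,3-dihydro-4H-chromen-4-one (target)
Conditions: BCl3 (excess), pentamethylbenzene, CH2Cl2, −78 → 0 °C; then MeOH, H2O
Reagents that add atoms: none
Why: Lewis-acid ether cleavage; BCl3 removes the three benzyl groups at low temperature, with pentamethylbenzene trapping the benzyl cations by Friedel–Crafts alkylation, and on warming it cleaves only the methyl ether peri to the C4 carbonyl through a six-membered boron chelate. The non-chelated 7-methoxy group and the diaryl ether should survive, and the 4'-oxygen is a weak donor while bound to boron, which disfavours ionisation at C2.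

## Compound list

1 | 1-bromo-3,5-dimethoxybenzene | COc1cc(Br)cc(OC)c1 | starting material
2 | [(2-bromo-4,6-dimethoxyphenyl)methylidene]dimethylammonium dichlorophosphate | COc1cc(Br)c(C=[N+](C)C)c(OC)c1.[O-]P(=O)(Cl)Cl | intermediate (not isolated)
3 | 2-bromo-4,6-dimethoxybenzaldehyde | COc1cc(Br)c(C=O)c(OC)c1 | intermediate
4 | 1-[4-(benzyloxy)-3-hydroxyphenyl]ethanone | CC(=O)c1ccc(OCc2ccccc2)c(O)c1 | starting material
5 | methyl 4-fluorobenzoate | COC(=O)c1ccc(F)cc1 | starting material
6 | methyl 4-[5-acetyl-2-(benzyloxy)phenoxy]benzoate | COC(=O)c1ccc(Oc2cc(C(C)=O)ccc2OCc2ccccc2)cc1 | intermediate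
7 | methyl 4-{2-(benzyloxy)-5-[(2E)-3-(2-bromo-4,6-dimethoxyphenyl)prop-2-enoyl]phenoxy}benzoate | COC(=O)c1ccc(Oc2cc(C(=O)/C=C/c3c(Br)cc(OC)cc3OC)ccc2OCc2ccccc2)cc1 | intermediate
8 | methyl 4-{2-(benzyloxy)-5-[3-(2-bromo-4,6-dimethoxyphenyl)propanoyl]phenoxy}benzoate | COC(=O)c1ccc(Oc2cc(C(=O)CCc3c(Br)cc(OC)cc3OC)ccc2OCc2ccccc2)cc1 | intermediate
9 | methyl 4-{2-(benzyloxy)-5-[(1S)-3-(2-bromo-4,6-dimethoxyphenyl)-1-hydroxypropyl]phenoxy}benzoate | COc1cc(Br)c(CC[C@H](O)c2ccc(OCc3ccccc3)c(Oc3ccc(C(=O)OC)cc3)c2)c(OC)c1 | intermediate (precursor of the key step)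
10 | methyl 4-{2-(benzyloxy)-5-[(2S)-5,7-dimethoxy-3,4-dihydro-2H-chromen-2-yl]phenoxy}benzoate | COc1cc(OC)c2c(c1)O[C@H](c1ccc(OCc3ccccc3)c(Oc3ccc(C(=O)OC)cc3)c1)CC2 | intermediate (product of the key step)
11 | 1-(2,4,6-trihydroxyphenyl)ethanone | CC(=O)c1c(O)cc(O)cc1O | starting material
12 | 1-[2,4-bis(benzyloxy)-6-hydroxyphenyl]ethanone | CC(=O)c1c(O)cc(OCc2ccccc2)cc1OCc1ccccc1 | intermediate
13 | 1-[2,4-bis(benzyloxy)-6-hydroxyphenyl]-3-(4-{2-(benzyloxy)-5-[(2S)-5,7-dimethoxy-3,4-dihydro-2H-chromen-2-yl]phenoxy}phenyl)propane-1,3-dione | COc1cc(OC)c2c(c1)O[C@H](c1ccc(OCc3ccccc3)c(Oc3ccc(C(=O)CC(=O)c4c(O)cc(OCc5ccccc5)cc4OCc4ccccc4)cc3)c1)CC2 | intermediate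
14 | 5,7-bis(benzyloxy)-2-(4-{2-(benzyloxy)-5-[(2S)-5,7-dimethoxy-3,4-dihydro-2H-chromen-2-yl]phenoxy}phenyl)-4H-chromen-4-one | COc1cc(OC)c2c(c1)O[C@H](c1ccc(OCc3ccccc3)c(Oc3ccc(-c4cc(=O)c5c(OCc6ccccc6)cc(OCc6ccccc6)cc5o4)cc3)c1)CC2 | intermediate
15 | 5,7-bis(benzyloxy)-2-(4-{2-(benzyloxy)-5-[(2S)-4-hydroxy-5,7-dimethoxy-3,4-dihydro-2H-chromen-2-yl]phenoxy}phenyl)-4H-chromen-4-one (C4 epimers) | COc1cc(OC)c2c(c1)O[C@H](c1ccc(OCc3ccccc3)c(Oc3ccc(-c4cc(=O)c5c(OCc6ccccc6)cc(OCc6ccccc6)cc5o4)cc3)c1)CC2O | intermediate
16 | (2S)-2-[4-(benzyloxy)-3-{4-[5,7-bis(benzyloxy)-4-oxo-4H-chromen-2-yl]phenoxy}phenyl]-5,7-dimethoxy-2,3-dihydro-4H-chromen-4-one | COc1cc(OC)c2c(c1)O[C@H](c1ccc(OCc3ccccc3)c(Oc3ccc(-c4cc(=O)c5c(OCc6ccccc6)cc(OCc6ccccc6)cc5o4)cc3)c1)CC2=O | intermediate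
17 | (2S)-2-{3-[4-(5,7-dihydroxy-4-oxo-4H-chromen-2-yl)phenoxy]-4-hydroxyphenyl}-5-hydroxy-7-methoxy-2,3-dihydro-4H-chromen-4-one | COc1cc(O)c2c(c1)O[C@H](c1ccc(O)c(Oc3ccc(-c4cc(=O)c5c(O)cc(O)cc5o4)cc3)c1)CC2=O | target

## Step count and least certain steps

Total step count: 12. Longest linear sequence: 10 steps (4 → 6 → 7 → 8 → 9 → 10 → 13 → 14 → 15 → 16 → 17; the branch from 1 is equally long, the branch from 11 has 6 steps).

**Step 6 (key step).** Most likely failure: β-hydride elimination from the palladium alkoxide outruns C–O reductive elimination, so the carbinol is oxidised and the C–Br bond reduced. The electron-rich ring A makes reductive elimination slower than for a simple aryl group. Fallback, which forms O1–C2 instead of O1–C8a: it sets out from ketone 8, which is reduced with the enantiomeric (S)-2-methyl-CBS-oxazaborolidine and BH3·SMe2 to the (1R)-bromo carbinol F1. Miyaura borylation (B2pin2, PdCl2(dppf), KOAc, dioxane, 90 °C) gives the pinacol boronate F2, and oxidation with NaBO3·4H2O in THF/H2O gives the phenol diol F3. A Mitsunobu cyclisation (PPh3, DIAD, THF, 0 °C) then closes ring C with inversion at the carbinol carbon and comes back to the route at 10. Its own weakness is partial ionisation of the activated benzylic alcohol, which would erode enantiomeric purity.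

**Step 8.** Most likely failure: slow or incomplete acylation, because the enolate of 12 lies between two ortho substituents and the ester of 10 is deactivated by its para-aryloxy group; self-condensation of 12 and retro-Claisen cleavage would then compete. Fallback, intramolecular acyl transfer instead of intermolecular acylation: it sets out from 10, which is saponified (LiOH, THF/MeOH/H2O) to the carboxylic acid F4. This is esterified with 12 (EDC·HCl, DMAP, CH2Cl2) to the 2-acetyl-3,5-bis(benzyloxy)phenyl ester F5. A Baker–Venkataraman rearrangement (KOH, pyridine, 50 °C) moves the aroyl group from oxygen to the enolate carbon and comes back to the route at 13.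

**Step 10.** Most likely failure: hydride abstraction at C2 instead of C4, if ring B competes with ring A as electron donor, followed by opening of ring C and loss of the stereocentre; elimination of the new C4 carbinol toward the 3,4-alkene is a second risk. Fallback, which deactivates ring B before the oxidation: it sets out from 14, whose three benzyl ethers are hydrogenolysed (H2, Pd(OH)2/C, THF/MeOH) to the triphenol F6. Acetylation (Ac2O, pyridine, DMAP) gives the triacetate F7, in which the 4'-acetoxy group no longer stabilises a cation at C2. DDQ in wet CH2Cl2 gives the 4-hydroxy triacetate F8, and Dess–Martin periodinane gives the flavanone triacetate F9. BCl3 (CH2Cl2, −78 → 0 °C) cleaves the peri-methyl ether, and the methanol quench, left at rt, removes the acetates by acid-catalysed methanolysis, coming back to the route at 17.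

**Step 12.** Most likely failure: C-benzylation of the electron-rich rings by benzyl cations, incomplete cleavage of the chelated methyl ether at the temperature where the benzyl ethers have already gone, or Lewis-acid-promoted opening of ring C with loss of configuration during the longer, warmer exposure the methyl ether needs. Fallback, which separates the two deprotections: it sets out from 16, whose benzyl ethers are removed by hydrogenolysis (H2, Pd/C, EtOAc/THF, rt, stopped at three equivalents of hydrogen) to give the 5-O-methyl triphenol F10. A short treatment with BCl3 (3 equiv, CH2Cl2, −78 → 0 °C) then cleaves only the chelated 5-methyl ether and comes back to the route at 17.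

## Further compounds

F1 | step 6 | methyl 4-{2-(benzyloxy)-5-[(1R)-3-(2-bromo-4,6-dimethoxyphenyl)-1-hydroxypropyl]phenoxy}benzoate | COc1cc(Br)c(CC[C@@H](O)c2ccc(OCc3ccccc3)c(Oc3ccc(C(=O)OC)cc3)c2)c(OC)c1
F2 | step 6 | methyl 4-{2-(benzyloxy)-5-[(1R)-3-[2,4-dimethoxy-6-(4,4,5,5-tetramethyl-1,3,2-dioxaborolan-2-yl)phenyl]-1-hydroxypropyl]phenoxy}benzoate | COc1cc(B2OC(C)(C)C(C)(C)O2)c(CC[C@@H](O)c2ccc(OCc3ccccc3)c(Oc3ccc(C(=O)OC)cc3)c2)c(OC)c1
F3 | step 6 | methyl 4-{2-(benzyloxy)-5-[(1R)-1-hydroxy-3-(2-hydroxy-4,6-dimethoxyphenyl)propyl]phenoxy}benzoate | COc1cc(O)c(CC[C@@H](O)c2ccc(OCc3ccccc3)c(Oc3ccc(C(=O)OC)cc3)c2)c(OC)c1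
F4 | step 8 | 4-{2-(benzyloxy)-5-[(2S)-5,7-dimethoxy-3,4-dihydro-2H-chromen-2-yl]phenoxy}benzoic acid | COc1cc(OC)c2c(c1)O[C@H](c1ccc(OCc3ccccc3)c(Oc3ccc(C(=O)O)cc3)c1)CC2
F5 | step 8 | 2-acetyl-3,5-bis(benzyloxy)phenyl 4-{2-(benzyloxy)-5-[(2S)-5,7-dimethoxy-3,4-dihydro-2H-chromen-2-yl]phenoxy}benzoate | COc1cc(OC)c2c(c1)O[C@H](c1ccc(OCc3ccccc3)c(Oc3ccc(C(=O)Oc4cc(OCc5ccccc5)cc(OCc5ccccc5)c4C(C)=O)cc3)c1)CC2
F6 | step 10 | 2-(4-{5-[(2S)-5,7-dimethoxy-3,4-dihydro-2H-chromen-2-yl]-2-hydroxyphenoxy}phenyl)-5,7-dihydroxy-4H-chromen-4-one | COc1cc(OC)c2c(c1)O[C@H](c1ccc(O)c(Oc3ccc(-c4cc(=O)c5c(O)cc(O)cc5o4)cc3)c1)CC2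
F7 | step 10 | 2-(4-{2-acetoxy-5-[(2S)-5,7-dimethoxy-3,4-dihydro-2H-chromen-2-yl]phenoxy}phenyl)-4-oxo-4H-chromene-5,7-diyl diacetate | COc1cc(OC)c2c(c1)O[C@H](c1ccc(OC(C)=O)c(Oc3ccc(-c4cc(=O)c5c(OC(C)=O)cc(OC(C)=O)cc5o4)cc3)c1)CC2
F8 | step 10 | 2-(4-{2-acetoxy-5-[(2S)-4-hydroxy-5,7-dimethoxy-3,4-dihydro-2H-chromen-2-yl]phenoxy}phenyl)-4-oxo-4H-chromene-5,7-diyl diacetate (C4 epimers) | COc1cc(OC)c2c(c1)O[C@H](c1ccc(OC(C)=O)c(Oc3ccc(-c4cc(=O)c5c(OC(C)=O)cc(OC(C)=O)cc5o4)cc3)c1)CC2O
F9 | step 10 | 2-(4-{2-acetoxy-5-[(2S)-5,7-dimethoxy-4-oxo-3,4-dihydro-2H-chromen-2-yl]phenoxy}phenyl)-4-oxo-4H-chromene-5,7-diyl diacetate | COc1cc(OC)c2c(c1)O[C@H](c1ccc(OC(C)=O)c(Oc3ccc(-c4cc(=O)c5c(OC(C)=O)cc(OC(C)=O)cc5o4)cc3)c1)CC2=O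
F10 | step 12 | (2S)-2-{3-[4-(5,7-dihydroxy-4-oxo-4H-chromen-2-yl)phenoxy]-4-hydroxyphenyl}-5,7-dimethoxy-2,3-dihydro-4H-chromen-4-one | COc1cc(OC)c2c(c1)O[C@H](c1ccc(O)c(Oc3ccc(-c4cc(=O)c5c(O)cc(O)cc5o4)cc3)c1)CC2=O
A1 | alternative 1 | (2S)-2-[4-(benzyloxy)-3-(4-bromophenoxy)phenyl]-7-methoxy-5-(methoxymethoxy)spiro[chromane-4,2'-[1,3]dithiane] | COc1cc(OCOC)c2c(c1)O[C@H](c1ccc(OCc3ccccc3)c(Oc3ccc(Br)cc3)c1)CC21SCCCS1
A2 | alternative 1 | (2R)-2-[4-(benzyloxy)-3-(4-bromophenoxy)phenyl]-2-[2-(1,3-dithian-2-yl)-5-methoxy-3-(methoxymethoxy)phenoxy]ethyl 4-methylbenzenesulfonate | COc1cc(OCOC)c(C2SCCCS2)c(c1)O[C@H](c1ccc(OCc3ccccc3)c(Oc3ccc(Br)cc3)c1)COS(=O)(=O)c1ccc(C)cc1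
A3 | alternative 2 | 2-{4-[2-(benzyloxy)-5-bromophenoxy]phenyl}-5-hydroxy-7-[(triisopropylsilyl)oxy]-4H-chromen-4-one | O=c1cc(-c2ccc(Oc3cc(Br)ccc3OCc3ccccc3)cc2)oc2cc(O[Si](C(C)C)(C(C)C)C(C)C)cc(O)c12
A4 | alternative 2 | 2-{4-[2-(benzyloxy)-5-bromophenoxy]phenyl}-6-(diazoacetyl)-4H-pyran-4-one | [N-]=[N+]=CC(=O)c1cc(=O)cc(-c2ccc(Oc3cc(Br)ccc3OCc3ccccc3)cc2)o1
A5 | alternative 2 | (triisopropylsiloxy)acetylene | C#CO[Si](C(C)C)(C(C)C)C(C)C
A6 | alternative 3 | (2S)-2-[4-(benzyloxy)-3-{4-[5,7-bis(benzyloxy)-4-oxo-4H-chromen-2-yl]phenoxy}phenyl]-7-methoxy-5-[(triisopropylsilyl)oxy]-2,3-dihydro-4H-chromen-4-one | COc1cc(O[Si](C(C)C)(C(C)C)C(C)C)c2c(c1)O[C@H](c1ccc(OCc3ccccc3)c(Oc3ccc(-c4cc(=O)c5c(OCc6ccccc6)cc(OCc6ccccc6)cc5o4)cc3)c1)CC2=O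
A7 | alternative 3 | 1-{2-[(4-(benzyloxy)-3-{4-[5,7-bis(benzyloxy)-4-oxo-4H-chromen-2-yl]phenoxy}phenyl)methoxy]-4-methoxy-6-[(triisopropylsilyl)oxy]phenyl}-2-diazoethanone | COc1cc(O[Si](C(C)C)(C(C)C)C(C)C)c(C(=O)C=[N+]=[N-])c(c1)OCc1ccc(OCc2ccccc2)c(Oc2ccc(-c3cc(=O)c4c(OCc5ccccc5)cc(OCc5ccccc5)cc4o3)cc2)c1
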